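One equivalent of nucleophile, free or bound as protonated nucleophile, consumes one equivalent of electrophile, and the nucleophile enters these flasks as protonated nucleophile, with free base beside it.

all flasks: electrophile 0.80 M
- south-east: free base 0.50 equiv; protonated nucleophile 1.1 equiv; run made earlier
- south-west: free base 0.50 equiv; protonated nucleophile 1.8 equiv; run made earlier
- flask: free base 0.500 equiv; protonated nucleophile 0.800 equiv; time 6.0 h

- south-east (time / h: electrophile / %, target / %): 0.500: 38, 59; 0.833: 32, 67; 1.50: 22, 76; 3.00: 15, 83; 6.00: 9, 89
- south-west (time / h: electrophile / %, target / %): 1.33: 12, 86; 2.50: 6, 96; 4.00: 0, 96; 5.00: 4, 98; 6.00: 1, 98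

(standard deviation of a reading: 1.5 percentage points)

- amounts and yields of target count crystals too
- given per volume of solution although it is solid: crystals
- steps under discussion: acid set free + free base <-> salt of the base; electrophile + nucleophile -> acid set free + target; crystals <-> target; nucleophile + acid set free <-> protonated nucleophile
- the earlier runs do not show how much of nucleophile is bound; that part of a forecast is a guess

* part of the electrophile that has reacted at 6.0 h
* share of the unused nucleophile that is free and not bound as protonated nucleophile, at 6.0 h

Let c be the part of the electrophile that has reacted. In the new flask the unused nucleophile is then the charge of protonated nucleophile minus c, so c has a ceiling, c_max, the nucleophile charge per electrophile charged: 80.0%. The nucleophile is the limiting reagent here, whereas the earlier runs were charged with 1.1 equiv and 1.8 equiv.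

Two chemists read those runs differently. The first expects the new flask to reach c_max by 6.0 h, since the south-west electrophile is down to 1% at 6.00 h. The second expects it to fall short, since the south-east run still holds 9% at 6.00 h despite its nucleophile charge. The forecast sides with the second: c = 75% (68% to 79.5%) and a free share fr = 32% (12% to 60%), on the ground that “binding is weak and reversible”.

The flask gives c = 75.9% and fr = 1.18%. The second chemist wins on c. The flask's fr lies below the forecast's low end of 12%. The gap to c_max, 4.1 percentage points, is unused nucleophile, nearly all of it bound. The first chemist's view holds at 60.0 h, where c stands at 80.0%, level with c_max.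

    acid set free + free base ⇌ salt of the base, settled at all times (K = 2.20 × 10⁵ L mol⁻¹)
    electrophile + nucleophile → acid set free + target (k = 0.0281 L mol⁻¹ s⁻¹)
    crystals ⇌ target, rate k3*(cs3 - [target]) while solid is left; crystals form when [target] > cs3 (solubility = 0.250 M, k = 0.0178 s⁻¹)
    nucleophile + acid set free ⇌ protonated nucleophile, settled at all times (K = 103 L mol⁻¹)

The neighbour flask is the same flask with 0.480 equiv of protonated nucleophile, less than its charge of free base. The same balance gives it c_max = 48.0%, and at 6.00 h its c is 48.0%, level with that ceiling. In the neighbour flask the first chemist's view therefore holds at the asked time. Its target, all forms counted, stands at 48.0%, less than the 52.0% of electrophile remaining.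

The earlier runs and the new flask come from a simulation on assumed constants, noise included.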